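**Retrosynthetic overview**
- The dihydrofuran ring is opened at its enol-ether C–O bond, giving a side-chain (2S)-diol on a dearomatized acylphloroglucinol; this ring is formed last.
- The secondary carbinol comes from a ketone by catalyst-controlled reduction.
- Key C–C disconnection: the bond from the quaternary ring carbon to the side-chain CH2. The ring carbon of deoxycohumulone phenolate attacks a bromomethyl ketone that acts as an enolonium equivalent, under a chiral ammonium ion pair; this step dearomatizes the ring and sets the quaternary centre.
- Deoxycohumulone comes from phlorisobutyrophenone and two prenyl bromides; the bromoketone comes from 3-hydroxy-3-methylbutan-2-one and bromine.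
- Ring order: the carbocycle is the purchased aromatic ring (dearomatized in the key step); the dihydrofuran is closed in the last step.

Assumption: phlorisobutyrophenone is bought as a catalogue compound, and the cinchonidinium salt in step 3 is taken to give the (6S) centre (if it gives 6R, the pseudoenantiomeric cinchoninium salt is used instead).

**Step 1**
Reactants: 1 phlorisobutyrophenone (2-methyl-1-(2,4,6-trihydroxyphenyl)propan-1-one); 2 prenyl bromide (1-bromo-3-methylbut-2-ene, 2.1 equiv)
Product: 3 deoxycohumulone (2-methyl-1-[2,4,6-trihydroxy-3,5-bis(3-methylbut-2-en-1-yl)phenyl]propan-1-one)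
Conditions: KOH (2.2 equiv), H2O, 0 °C
Reagents that add atoms: none
Why: Friedel–Crafts-type C-alkylation of the ambident phloroglucinolate, in which water solvates the phenolate oxygens so the soft allylic bromide is taken at the two free ring carbons to give the known 3,5-diprenyl compound (mono- and triprenyl by-products are removed by chromatography).

**Step 2**
Reactants: 4 3-hydroxy-3-methylbutan-2-one
Product: 5 1-bromo-3-hydroxy-3-methylbutan-2-one
Conditions: Br2 (1.0 equiv), MeOH, 0 °C to rt; H2O work-up
Reagents that add atoms: bromine (BrBr)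
Why: Acid-autocatalysed α-bromination of a ketone through its enol, which can form only toward the methyl group because the other α-carbon is fully substituted, so a single bromoketone results.

**Step 3**
Reactants: 3 deoxycohumulone; 5 1-bromo-3-hydroxy-3-methylbutan-2-one (1.2 equiv)
Product: 6 (6S)-3,5-dihydroxy-6-(3-hydroxy-3-methyl-2-oxobutyl)-4,6-bis(3-methylbut-2-en-1-yl)-2-(2-methylpropanoyl)cyclohexa-2,4-dien-1-one
Conditions: O-allyl-N-(9-anthracenylmethyl)cinchonidinium bromide (10 mol%), CsOH·H2O (1.2 equiv), 4 Å MS, toluene/CH2Cl2 3:1, −50 °C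
Reagents that add atoms: none
Why: Proposed new method: bromoketone 5 acts as an enolonium (a2) equivalent, so SN2 attack of a prenyl-bearing ring carbon of the phenolate of 3 (the two such carbons are equivalent by symmetry) on its CH2Br carbon joins two enolate-type α-carbons and dearomatizes the ring; the chiral ammonium cation ion-paired to the planar phenolate shields one face and sets the quaternary (6S) centre, the tight soft ion pair in a non-polar medium and the hindered tertiary-carbinol ketone disfavour O-alkylation and carbonyl addition, and the closest known reaction type is the cinchona-ammonium phase-transfer alkylative dearomatization of 3,5-diprenyl acylphloroglucinols combined with C-alkylation of 1,3-dicarbonyl anions by α-haloketones.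

**Step 4**
Reactants: 6 the (6S)-keto triketone from step 3
Product: 7 (6S)-6-[(2S)-2,3-dihydroxy-3-methylbutyl]-3,5-dihydroxy-4,6-bis(3-methylbut-2-en-1-yl)-2-(2-methylpropanoyl)cyclohexa-2,4-dien-1-one
Conditions: (R)-tetrahydro-1-methyl-3,3-diphenyl-1H,3H-pyrrolo[1,2-c][1,3,2]oxazaborole (20 mol%), catecholborane (5 equiv), toluene/CH2Cl2, −78 to −40 °C; then MeOH, pH 7 buffer
Reagents that add atoms: none
Why: Corey–Bakshi–Shibata reduction, in which the catalyst delivers hydride to the ketone face defined by the large borylated tertiary-carbinol side versus the small CH2 side and so gives the (2S) carbinol independently of the remote quaternary centre, while excess catecholborane only masks the OH groups as borates (the enolized triketone as its boron chelate) and leaves the trisubstituted alkenes untouched at low temperature.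

**Step 5**
Reactants: 7 the (6S,2'S)-diol from step 4
Product: 8 (2S,3aS)-6-hydroxy-2-(2-hydroxypropan-2-yl)-3a,7-bis(3-methylbut-2-en-1-yl)-5-(2-methylpropanoyl)-3,3a-dihydro-1-benzofuran-4(2H)-one (target)
Conditions: pyridinium p-toluenesulfonate (10 mol%), 4 Å MS, toluene, 50 °C
Reagents that add atoms: none
Why: Acid-catalysed intramolecular vinylogous esterification (addition–elimination of the secondary hydroxyl at the non-chelated enol carbon C5 next to the quaternary centre, with loss of water) closes the five-membered ring in preference to a six-membered ring through the tertiary hydroxyl and keeps the hydrogen-bonded acyl-enol unit, and because no bond to either stereocentre is touched the (2S,3aS) product, with the hydroxyisopropyl group trans to the angular prenyl group, follows directly from (6S,2'S).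

**Compound list**
1 | phlorisobutyrophenone, 2-methyl-1-(2,4,6-trihydroxyphenyl)propan-1-one | CC(C)C(=O)c1c(O)cc(O)cc1O | starting material
2 | prenyl bromide, 1-bromo-3-methylbut-2-ene | CC(C)=CCBr | starting material
3 | deoxycohumulone, 2-methyl-1-[2,4,6-trihydroxy-3,5-bis(3-methylbut-2-en-1-yl)phenyl]propan-1-one | CC(C)C(=O)c1c(O)c(CC=C(C)C)c(O)c(CC=C(C)C)c1O | intermediate
4 | 3-hydroxy-3-methylbutan-2-one | CC(=O)C(C)(C)O | starting material
5 | 1-bromo-3-hydroxy-3-methylbutan-2-one | BrCC(=O)C(C)(C)O | intermediate
6 | (6S)-3,5-dihydroxy-6-(3-hydroxy-3-methyl-2-oxobutyl)-4,6-bis(3-methylbut-2-en-1-yl)-2-(2-methylpropanoyl)cyclohexa-2,4-dien-1-one | CC(C)=CCC1=C(O)[C@](CC=C(C)C)(CC(=O)C(C)(C)O)C(=O)C(C(=O)C(C)C)=C1O | intermediate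
7 | (6S)-6-[(2S)-2,3-dihydroxy-3-methylbutyl]-3,5-dihydroxy-4,6-bis(3-methylbut-2-en-1-yl)-2-(2-methylpropanoyl)cyclohexa-2,4-dien-1-one | CC(C)=CCC1=C(O)[C@](CC=C(C)C)(C[C@H](O)C(C)(C)O)C(=O)C(C(=O)C(C)C)=C1O | intermediate
8 | (2S,3aS)-6-hydroxy-2-(2-hydroxypropan-2-yl)-3a,7-bis(3-methylbut-2-en-1-yl)-5-(2-methylpropanoyl)-3,3a-dihydro-1-benzofuran-4(2H)-one | CC(C)=CCC1=C2O[C@H](C(C)(C)O)C[C@]2(CC=C(C)C)C(=O)C(C(=O)C(C)C)=C1O | target

**Step count**
Total steps: 5. Longest linear sequence: 4 (steps 1, 3, 4, 5); step 2 is a one-step side branch.

**Three steps most likely to fail, each with one fallback**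

Step 3 (O-alkylation instead of C-alkylation, or low enantioselectivity). The fallback sets out from 5 (with 3) and comes back at 6. Bromoketone 5 is condensed with hydroxylamine hydrochloride and NaOAc to 1-bromo-3-hydroxy-3-methylbutan-2-one oxime F1. Na2CO3 converts this in the flask into 2-methyl-3-nitrosobut-3-en-2-ol F2, a soft conjugate acceptor that is still an enolonium equivalent. The ammonium-paired phenolate of 3 adds to it through carbon under the same chiral phase-transfer salt, giving (6S)-3,5-dihydroxy-6-[3-hydroxy-2-(hydroxyimino)-3-methylbutyl]-4,6-bis(3-methylbut-2-en-1-yl)-2-(2-methylpropanoyl)cyclohexa-2,4-dien-1-one F3. Aqueous TiCl3 buffered with NH4OAc then cleaves the oxime to ketone 6.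

Step 4 (poor face selection on a ketone hindered on both sides, or interference by the acidic OH groups). The fallback sets out from 5 (with 3) and comes back at 7; the carbinol centre is made on the small reagent before the coupling. Bromoketone 5 is reduced with the same oxazaborolidine and catecholborane, or with a ketoreductase, to (R)-1-bromo-3-methylbutane-2,3-diol F4. K2CO3 closes this to (S)-2-(oxiran-2-yl)propan-2-ol F5. The epoxide is opened at its CH2 terminus by the ring carbon of the phenolate of 3 under the ion-pair conditions of step 3 (0 °C), giving diol 7 directly. The epoxide is a weaker electrophile than 5, so this coupling is expected to be slower and lower-yielding.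

Step 5 (closure at the wrong carbonyl, ring closure through the tertiary hydroxyl, or acid damage to the diol and prenyl groups). The fallback sets out from 7 and comes back at 8. The free, non-chelated C5 enol is O-methylated with trimethylsilyldiazomethane (toluene/MeOH) to (6S)-6-[(2S)-2,3-dihydroxy-3-methylbutyl]-3-hydroxy-5-methoxy-4,6-bis(3-methylbut-2-en-1-yl)-2-(2-methylpropanoyl)cyclohexa-2,4-dien-1-one F6. The secondary hydroxyl then displaces the methoxy group by intramolecular addition–elimination (catalytic camphorsulfonic acid, toluene, rt), which fixes the site of closure at C5 and gives 8 with both stereocentres unchanged.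

**Further compounds**
F1 | step 3 | 1-bromo-3-hydroxy-3-methylbutan-2-one oxime | BrCC(=NO)C(C)(C)O
F2 | step 3 | 2-methyl-3-nitrosobut-3-en-2-ol | C=C(N=O)C(C)(C)O
F3 | step 3 | (6S)-3,5-dihydroxy-6-[3-hydroxy-2-(hydroxyimino)-3-methylbutyl]-4,6-bis(3-methylbut-2-en-1-yl)-2-(2-methylpropanoyl)cyclohexa-2,4-dien-1-one | CC(C)=CCC1=C(O)[C@](CC=C(C)C)(CC(=NO)C(C)(C)O)C(=O)C(C(=O)C(C)C)=C1O
F4 | step 4 | (R)-1-bromo-3-methylbutane-2,3-diol | BrC[C@H](O)C(C)(C)O
F5 | step 4 | (S)-2-(oxiran-2-yl)propan-2-ol | CC(C)(O)[C@@H]1CO1
F6 | step 5 | (6S)-6-[(2S)-2,3-dihydroxy-3-methylbutyl]-3-hydroxy-5-methoxy-4,6-bis(3-methylbut-2-en-1-yl)-2-(2-methylpropanoyl)cyclohexa-2,4-dien-1-one | CC(C)=CCC1=C(OC)[C@](CC=C(C)C)(C[C@H](O)C(C)(C)O)C(=O)C(C(=O)C(C)C)=C1O
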